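## The problem

The target **24** is a flavonol methyl ether: a 4H-chromen-4-one whose pyranone ring C carries a methoxy group at C3 and ring B at C2, fused to a pentasubstituted ring A. It has no stereocentre, so nothing has to be set or relayed, and the whole difficulty is regiochemical. Ring A is a 2-methylphloroglucinol in which the three oxygens all differ: O1 is the ring oxygen on C8a, C7 carries a methyl ether and C5 a free hydroxyl, and the methyl group sits on C8, not C6. Methylphloroglucinol itself offers no handle for telling these oxygens apart, and a ketone flanked by two free hydroxyls would close ring C in both directions. Ring B holds a methyl ether between two free hydroxyls, the kind of ether that Lewis acids attack first, and the C5 oxygen lies peri to the C4 carbonyl, so the protecting groups must come off under neutral conditions and the electron-rich phenols should be unveiled last. The methoxyacetyl unit that supplies C4, C3 and the 3-methoxy group is also awkward as an acylium ion, which is prone to lose carbon monoxide. The feature that invites a de novo construction of ring A is the triad C8a(O)–C8(CH3)–C7(OCH3): it corresponds to a ketene carbonyl carbon joined to the two carbons of 1-methoxyprop-1-yne, while C4a–C5(O)–C6 is the three-carbon remainder of a 3-alkoxycyclobutenone. The ring can therefore be made with every substituent in place and with C4a as the only free position ortho to the new hydroxyl.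

## Retrosynthesis

**Deprotection.** The three free hydroxyls of **24** are traced to benzyl ethers in the protected flavone **23**; only three O–CH2Ph bonds are cut. Benzyl is preferred to methyl or isopropyl because hydrogenolysis is neutral, whereas a Lewis acid able to cleave a C5 ether would also threaten the 3-methoxy group and the ring B methyl ether between two oxygens. The forward step must leave the C2=C3 bond of the flavone intact.

**Ring C.** In **23** the O1–C2 bond is cut to give the 1,3-diketone **22**. The bond between C3 and the ring B carbonyl is then cut by a Baker–Venkataraman retron to the aryl ester **21**, which comes from the hydroxy ketone **16** and the acid **19** (through its chloride **20**). This is preferred to a chalcone followed by Algar–Flynn–Oyamada oxidation, which tends to give aurones when the position next to the ketone carries an alkoxy group. It is also preferred to oxygenating C3 after the flavone is built, which costs two more steps. The forward sequence asks only that O1 be the single free hydroxyl next to the ketone, which the benzyl ether on the C5 oxygen guarantees.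

**The C4–C4a bond.** Ketone **16** is simplified to its methoxymethyl ether **15**, and the C4–C4a bond is cut to the aryllithium **14** and the Weinreb amide **13**; **14** arises by directed metalation of the methoxymethyl ether **12** of phenol **11**. Esterification of **11** and a Fries shift would be one step shorter. It was set aside because the Lewis acid endangers the benzyl ether, the alpha-methoxy acylium ion can lose carbon monoxide, and ortho versus para migration is not secured. The aryl anion route places the acyl group at the carbon flanked by two oxygens without acid.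

**Ring A (key disconnection).** Phenol **11** is cut at C8–C8a, C6–C7 and C4a–C8a to 3-(benzyloxy)cyclobut-2-en-1-one **3** and 1-methoxyprop-1-yne **6**. The forward reaction passes through vinylketene **7**, vinylcyclobutenone **8**, dienylketene **9** and dienone **10**. Selective alkylation of a preformed methylphloroglucinol could not deliver three different oxygens. Here each oxygen arrives with its own substituent (H, CH3, CH2Ph), and the precursors are four- and three-carbon fragments. The forward step needs one orientation of the ketene–alkyne addition.

**The small fragments.** Cyclobutenone **3** is cut at its enol ether C–O bond to commercial 3-ethoxycyclobut-2-en-1-one **1** and benzyl alcohol **2**. Alkyne **6** is cut at its C–CH3 bond to sodium methoxyethynide **5**, formed from chloroacetaldehyde dimethyl acetal **4**. Acid **19** comes from its benzyl ester **18**, the perbenzylation product of commercial 3,5-dihydroxy-4-methoxybenzoic acid **17**.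

## Roads not taken

**Alternative 1:** The cut is C4–C4a with O1 already in place. The phenol 3-methoxy-2-methyl-5-(propan-2-yloxy)phenol A3 would be joined through oxygen to a 2-methoxy-3-arylacrylic acid, giving the aryloxyacrylic acid A2. Its mixed anhydride with (CF3CO)2O would acylate C4a and close ring C to the tris(isopropyl) flavone A1, and BCl3 would then give **24**.
- Merits: the ring closure is intramolecular at the only free ortho position, and ring C is made in one step where the chosen plan needs three.
- Weak points: A3 carries the same three-way differentiation as **11**, so the ring A problem is presupposed, not solved. A2 needs O-vinylation of a hindered phenol with control of alkene geometry. The final BCl3 step must spare the 3-methoxy group and the ring B methyl ether between two oxygens.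
- Comparison: this road is shorter after the phenol. The chosen plan sets against it a construction of the differentiated phenol itself and a neutral final deprotection.

**Alternative 2:** The cut is C7–C8, with ring A closed last onto a finished pyranone. LiN(SiMe3)2 would deprotonate the ethyl group of the pyranone keto ester A5 at its vinylogous position; the carbanion would attack the side-chain ester and, after tautomerisation, give the 5,7-dihydroxy-8-methylflavone A4. Selective methylation of the unchelated 7-hydroxyl and hydrogenolysis would finish.
- Merits: the methyl group is fixed on C8 by construction, no pericyclic step is needed, and the C5 hydroxyl arrives free and is distinguished from the C7 hydroxyl by chelation. In these respects this road is better than the chosen one.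
- Weak points: A5 is a fully substituted 4-pyranone that is harder to make than any compound of the chosen route. The beta-keto ester methylene is deprotonated before the ethyl group, so the ester must be attacked while it is an enolate, by a polyanion. The pyranone is itself open to nucleophilic ring opening.
- Comparison: the chosen plan sets against it two small, accessible fragments and a shorter, better precedented sequence.

**Alternative 3:** The cut is O1–C8a. The fluoroarene A8 would be lithiated next to fluorine and carried to the 2-fluoroaryl 1,3-diketone A7. With K2CO3 the enolate oxygen would displace fluoride to give A6, which is identical with **23**, so the last step is shared.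
- Merits: fluorine marks C8a unambiguously and is a strong ortho director, so acylation at C4a is at least as secure as the metalation of **12**. No phenol protection and release is needed.
- Weak points: A8 has the same 1,2,3,5 pattern as **11** and must itself be made over several steps. The substitution takes place on a ring whose only activating group is a carbonyl cross-conjugated with two alkoxy donors, so it should need heat and base, under which a 1,3-diketone can cleave.
- Comparison: the two roads are about equal in length. The chosen plan sets against it a ring A made convergently from acyclic pieces and a ring C closure by well-tried condensation chemistry.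

Key step: step 3

Assumption: 3-ethoxycyclobut-2-en-1-one (**1**), N,2-dimethoxy-N-methylacetamide (**13**) and 3,5-dihydroxy-4-methoxybenzoic acid (**17**) are taken as purchasable.

## Route

Step 1
Reactants: 1 3-ethoxycyclobut-2-en-1-one; 2 benzyl alcohol
Product: 3 3-(benzyloxy)cyclobut-2-en-1-one
Conditions: BnOH (3 equiv), PPTS (5 mol%), toluene, 50 °C, reduced pressure (EtOH removed)
Reagents that add atoms: none
Why: Acid-catalysed transetherification of a vinylogous ester: protonation of the enone oxygen makes C3 electrophilic, benzyl alcohol adds and ethanol is lost; removal of the lower-boiling ethanol drives the exchange, and the mild anhydrous acid avoids hydrolysis to the dione.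

Step 2
Reactants: 4 2-chloro-1,1-dimethoxyethane (chloroacetaldehyde dimethyl acetal)
Product: 6 1-methoxyprop-1-yne, via sodium methoxyethynide 5 (not isolated)
Conditions: NaNH2 (3.1 equiv), liq. NH3, −33 °C; then MeI (1.0 equiv), −33 °C; distillation
Reagents that add atoms: iodomethane, CI
Why: Sodium amide effects twofold elimination (methanol, then hydrogen chloride) from the chloroacetal and deprotonates the resulting methoxyethyne; the acetylide 5 is then C-methylated by iodomethane (acetylide alkylation) and the volatile ynol ether is distilled off.

Step 3
Reactants: 3 3-(benzyloxy)cyclobut-2-en-1-one; 6 1-methoxyprop-1-yne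
Product: 11 5-(benzyloxy)-3-methoxy-2-methylphenol, via vinylketene 7 (not isolated), via 4-vinylcyclobutenone 8 (not isolated), via dienylketene 9 (not isolated), via cyclohexadienone 10 (not isolated)
Conditions: toluene, sealed tube, 80 → 120 °C (6 in twofold excess); then K2CO3, MeOH, rt
Reagents that add atoms: none
Why: Danheiser benzannulation: thermal four-electron electrocyclic opening of 3 gives the alkoxyvinylketene 7. The ynol ether 6 adds across the ketene C=C bond in a [2+2] cycloaddition, its methyl-bearing carbon bonding to the ketene carbonyl carbon (C8–C8a) and its methoxy-bearing carbon to the ketene alpha carbon (C6–C7), to give 8. A second four-electron opening of 8 gives the dienylketene 9, whose thermally allowed disrotatory six-electron electrocyclisation forms C4a–C8a and closes ring A as the dienone 10, which tautomerises to the phenol. The closest known reaction type is the benzannulation of 3-alkyl- and 3-arylcyclobutenones with alkoxy- and silyloxyalkynes; the benzyloxy group sits on the vinyl arm of the ketene as a spectator, and a 3-alkoxy-4-vinylcyclobutenone like 8 is the species that opens in every such cascade. No stereocentre is created, since 8 is racemic and is consumed. The selectivity needed is the orientation of the [2+2] step, which the polarisation of the ynol ether secures (its beta carbon is the nucleophile, the ketene carbonyl carbon the electrophile), so methyl ends ortho and methoxy meta to the new hydroxyl. A methyl ynol ether has no hydrogen for retro-ene loss of ketene and so tolerates the temperature that the donor-stabilised cyclobutenone should need; excess alkyne intercepts 7 before it dimerises, and the carbonate methanolysis returns any phenol acylated by the ketene.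

Step 4
Reactants: 11 5-(benzyloxy)-3-methoxy-2-methylphenol
Product: 12 1-(benzyloxy)-3-methoxy-5-(methoxymethoxy)-4-methylbenzene
Conditions: NaH, MOMCl, THF–DMF, 0 °C → rt
Reagents that add atoms: chloromethyl methyl ether, COCCl
Why: Williamson-type O-alkylation of the sodium phenoxide; the acetal serves as the directing group of the next step and is later removed by mild acid that leaves the benzyl ether alone.

Step 5
Reactants: 12 1-(benzyloxy)-3-methoxy-5-(methoxymethoxy)-4-methylbenzene; 13 N,2-dimethoxy-N-methylacetamide
Product: 15 1-[6-(benzyloxy)-4-methoxy-2-(methoxymethoxy)-3-methylphenyl]-2-methoxyethan-1-one, via aryllithium 14 (not isolated)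
Conditions: n-BuLi (1.15 equiv), THF, 0 °C; then 13, −78 → 0 °C; aq. NH4Cl
Reagents that add atoms: none
Why: Directed ortho-metalation followed by Weinreb ketone synthesis: the chelating methoxymethoxy group delivers butyllithium to the C–H flanked by two oxygens (the future C4a), while the other ring C–H is shielded by the methoxy group whose methyl is pushed toward it by the neighbouring C-methyl; 14 adds to 13 to give a chelated tetrahedral adduct that releases the ketone only on work-up, so neither over-addition nor an acylium ion is involved.

Step 6
Reactants: 15 1-[6-(benzyloxy)-4-methoxy-2-(methoxymethoxy)-3-methylphenyl]-2-methoxyethan-1-one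
Product: 16 1-[6-(benzyloxy)-2-hydroxy-4-methoxy-3-methylphenyl]-2-methoxyethan-1-one
Conditions: 3 M HCl, MeOH, 50 °C
Reagents that add atoms: none
Why: Acid-catalysed acetal cleavage (transacetalisation to dimethoxymethane); the phenol ortho to the ketone is released readily, while aryl benzyl and methyl ethers and the alpha-methoxy ketone are stable to dilute acid in methanol.

Step 7
Reactants: 17 3,5-dihydroxy-4-methoxybenzoic acid
Product: 18 benzyl 3,5-bis(benzyloxy)-4-methoxybenzoate
Conditions: BnBr (3.5 equiv), K2CO3, DMF, 60 °C
Reagents that add atoms: benzyl bromide, BrCc1ccccc1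
Why: Williamson etherification of both phenols and O-alkylation of the carboxylate under standard carbonate conditions; benzylating all three acidic groups removes any chemoselectivity question.

Step 8
Reactants: 18 benzyl 3,5-bis(benzyloxy)-4-methoxybenzoate
Product: 19 3,5-bis(benzyloxy)-4-methoxybenzoic acid
Conditions: NaOH, THF–MeOH–H2O, 60 °C; then aq. HCl
Reagents that add atoms: sodium hydroxide, [Na+].[OH-]
Why: Saponification of the benzyl ester by acyl–oxygen cleavage; aryl benzyl ethers are inert to aqueous hydroxide.

Step 9
Reactants: 16 1-[6-(benzyloxy)-2-hydroxy-4-methoxy-3-methylphenyl]-2-methoxyethan-1-one; 19 3,5-bis(benzyloxy)-4-methoxybenzoic acid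
Product: 21 3-(benzyloxy)-5-methoxy-2-(methoxyacetyl)-6-methylphenyl 3,5-bis(benzyloxy)-4-methoxybenzoate, via acid chloride 20 (not isolated)
Conditions: 19, (COCl)2, DMF (cat.), CH2Cl2, rt, evaporate; then 16, Et3N, DMAP (cat.), CH2Cl2, 0 °C → rt
Reagents that add atoms: none
Why: Acid chloride formation with oxalyl chloride under DMF catalysis, then DMAP-catalysed O-acylation of the hindered, hydrogen-bonded phenol; this is the only free hydroxyl, the C5 oxygen being benzylated.

Step 10
Reactants: 21 3-(benzyloxy)-5-methoxy-2-(methoxyacetyl)-6-methylphenyl 3,5-bis(benzyloxy)-4-methoxybenzoate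
Product: 22 1-[6-(benzyloxy)-2-hydroxy-4-methoxy-3-methylphenyl]-3-[3,5-bis(benzyloxy)-4-methoxyphenyl]-2-methoxypropane-1,3-dione (racemic)
Conditions: LiHMDS (3 equiv), THF, −78 → 0 °C; aq. HCl
Reagents that add atoms: none
Why: Baker–Venkataraman rearrangement: the ketone enolate at the methoxy-bearing carbon attacks the neighbouring aryl ester through a six-membered transition state and the aroyl group shifts from O to C; the new stereocentre at C2 of the dione is racemic and enolisable and disappears in the next step.

Step 11
Reactants: 22 1-[6-(benzyloxy)-2-hydroxy-4-methoxy-3-methylphenyl]-3-[3,5-bis(benzyloxy)-4-methoxyphenyl]-2-methoxypropane-1,3-dione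
Product: 23 5-(benzyloxy)-2-[3,5-bis(benzyloxy)-4-methoxyphenyl]-3,7-dimethoxy-8-methyl-4H-chromen-4-one
Conditions: p-TsOH·H2O (0.2 equiv), toluene, 90 °C
Reagents that add atoms: none
Why: Acid-catalysed cyclodehydration: the free phenol adds to the ring B carbonyl to give a cyclic hemiketal that loses water, forming the O1–C2 bond and the C2=C3 double bond; closure can occur only through O1 because the C5 oxygen is benzylated.

Step 12
Reactants: 23 5-(benzyloxy)-2-[3,5-bis(benzyloxy)-4-methoxyphenyl]-3,7-dimethoxy-8-methyl-4H-chromen-4-one
Product: 24 2-(3,5-dihydroxy-4-methoxyphenyl)-5-hydroxy-3,7-dimethoxy-8-methyl-4H-chromen-4-one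
Conditions: H2 (1 atm), Pd/C (10 wt% palladium on carbon), EtOAc–MeOH, rt
Reagents that add atoms: none
Why: Catalytic hydrogenolysis of three aryl benzyl ethers; the tetrasubstituted C2=C3 bond of the flavone (a vinylogous ester) and the methyl ethers should not be touched under these conditions.

## Compound list

1 | 3-ethoxycyclobut-2-en-1-one | CCOC1=CC(=O)C1 | starting material
2 | benzyl alcohol | OCc1ccccc1 | starting material
3 | 3-(benzyloxy)cyclobut-2-en-1-one | O=C1C=C(OCc2ccccc2)C1 | intermediate
4 | 2-chloro-1,1-dimethoxyethane | COC(CCl)OC | starting material
5 | sodium 2-methoxyethyn-1-ide | [Na+].[C-]#COC | intermediate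
6 | 1-methoxyprop-1-yne | COC#CC | intermediate
7 | 3-(benzyloxy)buta-1,3-dien-1-one | O=C=CC(=C)OCc1ccccc1 | intermediate
8 | 4-[1-(benzyloxy)ethenyl]-3-methoxy-2-methylcyclobut-2-en-1-one (racemic) | O=C1C(C)=C(OC)C1C(=C)OCc1ccccc1 | intermediate
9 | (3E)-5-(benzyloxy)-3-methoxy-2-methylhexa-1,3,5-trien-1-one | O=C=C(C)/C(OC)=C\C(=C)OCc1ccccc1 | intermediate
10 | 5-(benzyloxy)-3-methoxy-2-methylcyclohexa-2,4-dien-1-one | O=C1CC(OCc2ccccc2)=CC(OC)=C1C | intermediate
11 | 5-(benzyloxy)-3-methoxy-2-methylphenol | COc1cc(OCc2ccccc2)cc(O)c1C | intermediate
12 | 1-(benzyloxy)-3-methoxy-5-(methoxymethoxy)-4-methylbenzene | COCOc1cc(OCc2ccccc2)cc(OC)c1C | intermediate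
13 | N,2-dimethoxy-N-methylacetamide | COCC(=O)N(C)OC | starting material
14 | [6-(benzyloxy)-4-methoxy-2-(methoxymethoxy)-3-methylphenyl]lithium | [Li]c1c(OCOC)c(C)c(OC)cc1OCc1ccccc1 | intermediate
15 | 1-[6-(benzyloxy)-4-methoxy-2-(methoxymethoxy)-3-methylphenyl]-2-methoxyethan-1-one | COCC(=O)c1c(OCOC)c(C)c(OC)cc1OCc1ccccc1 | intermediate
16 | 1-[6-(benzyloxy)-2-hydroxy-4-methoxy-3-methylphenyl]-2-methoxyethan-1-one | COCC(=O)c1c(O)c(C)c(OC)cc1OCc1ccccc1 | intermediate
17 | 3,5-dihydroxy-4-methoxybenzoic acid | COc1c(O)cc(cc1O)C(O)=O | starting material
18 | benzyl 3,5-bis(benzyloxy)-4-methoxybenzoate | COc1c(OCc2ccccc2)cc(cc1OCc1ccccc1)C(=O)OCc1ccccc1 | intermediate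
19 | 3,5-bis(benzyloxy)-4-methoxybenzoic acid | COc1c(OCc2ccccc2)cc(cc1OCc1ccccc1)C(O)=O | intermediate
20 | 3,5-bis(benzyloxy)-4-methoxybenzoyl chloride | COc1c(OCc2ccccc2)cc(cc1OCc1ccccc1)C(Cl)=O | intermediate
21 | 3-(benzyloxy)-5-methoxy-2-(methoxyacetyl)-6-methylphenyl 3,5-bis(benzyloxy)-4-methoxybenzoate | COCC(=O)c1c(OC(=O)c2cc(OCc3ccccc3)c(OC)c(OCc3ccccc3)c2)c(C)c(OC)cc1OCc1ccccc1 | intermediate
22 | 1-[6-(benzyloxy)-2-hydroxy-4-methoxy-3-methylphenyl]-3-[3,5-bis(benzyloxy)-4-methoxyphenyl]-2-methoxypropane-1,3-dione (racemic) | COC(C(=O)c1c(O)c(C)c(OC)cc1OCc1ccccc1)C(=O)c1cc(OCc2ccccc2)c(OC)c(OCc2ccccc2)c1 | intermediate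
23 | 5-(benzyloxy)-2-[3,5-bis(benzyloxy)-4-methoxyphenyl]-3,7-dimethoxy-8-methyl-4H-chromen-4-one | COc1cc(OCc2ccccc2)c2c(=O)c(OC)c(-c3cc(OCc4ccccc4)c(OC)c(OCc4ccccc4)c3)oc2c1C | intermediate
24 | 2-(3,5-dihydroxy-4-methoxyphenyl)-5-hydroxy-3,7-dimethoxy-8-methyl-4H-chromen-4-one | COc1cc(O)c2c(=O)c(OC)c(-c3cc(O)c(OC)c(O)c3)oc2c1C | target

## Step count and risks

Total: 12 steps. Longest linear sequence: 9 steps (steps 1, 3, 4, 5, 6, 9, 10, 11, 12) from **1**; steps 2 and 7–8 are side branches.

**Step 3 (key step).** The donor-stabilised cyclobutenone may open only at a temperature at which the alkoxyvinylketene dimerises, polymerises or acylates the product phenol faster than the ynol ether traps it; the ynol ether may also be lost by volatility or oligomerisation on long heating. The fallback abandons the pericyclic construction and installs the C5 oxygen on a preformed arene by sterically controlled C–H functionalisation. It does not start from a compound of the route but from commercial 3-methoxy-2-methylphenol F1. This is converted with NaH and MOMCl into 1-methoxy-3-(methoxymethoxy)-2-methylbenzene F2. Iridium-catalysed C–H borylation ([Ir(OMe)(cod)]2, 4,4'-di-tert-butyl-2,2'-bipyridine, B2pin2) should occur at the only C–H with no ortho substituent and give 2-[3-methoxy-5-(methoxymethoxy)-4-methylphenyl]-4,4,5,5-tetramethyl-1,3,2-dioxaborolane F3. Oxidation with H2O2 and NaOH gives 3-methoxy-5-(methoxymethoxy)-4-methylphenol F4, and benzylation (BnBr, K2CO3) returns to the route at **12**.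

**Step 5.** Metalation may occur in part at the other ring C–H (between the methoxy and benzyloxy groups), butyllithium may deprotonate the benzylic CH2 of the benzyl ether and trigger a Wittig shift, or the hindered aryllithium may enolise the amide instead of adding to it. The fallback sets out from **11** and uses the free hydroxyl as the regiochemical control. Magnesium-mediated ortho-formylation (MgCl2, Et3N, paraformaldehyde, MeCN, reflux) should give 6-(benzyloxy)-2-hydroxy-4-methoxy-3-methylbenzaldehyde F5. Protection (NaH, MOMCl) gives 6-(benzyloxy)-4-methoxy-2-(methoxymethoxy)-3-methylbenzaldehyde F6. Addition of methoxymethyllithium (from Bu3SnCH2OMe and n-BuLi, THF, −78 °C) gives 1-[6-(benzyloxy)-4-methoxy-2-(methoxymethoxy)-3-methylphenyl]-2-methoxyethan-1-ol F7, and Dess–Martin oxidation comes back at **15**.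

**Step 1.** The strained enone may suffer acid-promoted hydrolysis or ring cleavage before the exchange is complete, or the equilibrium may stall. The fallback sets out from **1**: hydrolysis with dilute aqueous HCl gives cyclobutane-1,3-dione F8, and Mitsunobu O-alkylation of this vinylogous acid with benzyl alcohol **2** (PPh3, DIAD, THF) comes back at **3**.

**Step 10.** The base may cleave the hindered aryl ester (returning **16**) faster than the alpha-methoxy ketone enolate attacks it, or enolisation may be slow because of the flanking substituents. The fallback sets out from **15** and the acid chloride **20** and forms the same C–C bond intermolecularly. The lithium enolate of **15** (LiHMDS, THF, −78 °C) is acylated with **20** to give 1-[6-(benzyloxy)-4-methoxy-2-(methoxymethoxy)-3-methylphenyl]-3-[3,5-bis(benzyloxy)-4-methoxyphenyl]-2-methoxypropane-1,3-dione F9. HCl in MeOH then removes the acetal and cyclodehydrates in one operation, coming back at **23**.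

**Step 12.** Saturation of the C2=C3 bond may compete, or cleavage of the hindered benzyl ether on the C5 oxygen may be incomplete. The fallback sets out from **23** and replaces hydrogenolysis by Lewis acid debenzylation with BCl3 and pentamethylbenzene as cation scavenger (CH2Cl2, −78 °C), which at that temperature should spare the methyl ethers. It arrives directly at **24**, and no new compound arises (F0).

## Further compounds

F1 | step 3 | 3-methoxy-2-methylphenol | COc1cccc(O)c1C
F2 | step 3 | 1-methoxy-3-(methoxymethoxy)-2-methylbenzene | COCOc1cccc(OC)c1C
F3 | step 3 | 2-[3-methoxy-5-(methoxymethoxy)-4-methylphenyl]-4,4,5,5-tetramethyl-1,3,2-dioxaborolane | COCOc1cc(B2OC(C)(C)C(C)(C)O2)cc(OC)c1C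
F4 | step 3 | 3-methoxy-5-(methoxymethoxy)-4-methylphenol | COCOc1cc(O)cc(OC)c1C
F5 | step 5 | 6-(benzyloxy)-2-hydroxy-4-methoxy-3-methylbenzaldehyde | O=Cc1c(O)c(C)c(OC)cc1OCc1ccccc1
F6 | step 5 | 6-(benzyloxy)-4-methoxy-2-(methoxymethoxy)-3-methylbenzaldehyde | O=Cc1c(OCOC)c(C)c(OC)cc1OCc1ccccc1
F7 | step 5 | 1-[6-(benzyloxy)-4-methoxy-2-(methoxymethoxy)-3-methylphenyl]-2-methoxyethan-1-ol (racemic) | COCC(O)c1c(OCOC)c(C)c(OC)cc1OCc1ccccc1
F8 | step 1 | cyclobutane-1,3-dione | O=C1CC(=O)C1
F9 | step 10 | 1-[6-(benzyloxy)-4-methoxy-2-(methoxymethoxy)-3-methylphenyl]-3-[3,5-bis(benzyloxy)-4-methoxyphenyl]-2-methoxypropane-1,3-dione (racemic) | COC(C(=O)c1c(OCOC)c(C)c(OC)cc1OCc1ccccc1)C(=O)c1cc(OCc2ccccc2)c(OC)c(OCc2ccccc2)c1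
F0 | step 12 | none | none
A1 | alternative 1 | 2-[4-methoxy-3,5-di(propan-2-yloxy)phenyl]-3,7-dimethoxy-8-methyl-5-(propan-2-yloxy)-4H-chromen-4-one | COc1cc(OC(C)C)c2c(=O)c(OC)c(-c3cc(OC(C)C)c(OC)c(OC(C)C)c3)oc2c1C
A2 | alternative 1 | (2E)-2-methoxy-3-[4-methoxy-3,5-di(propan-2-yloxy)phenyl]-3-[3-methoxy-2-methyl-5-(propan-2-yloxy)phenoxy]prop-2-enoic acid | OC(=O)/C(OC)=C(\Oc1cc(OC(C)C)cc(OC)c1C)c1cc(OC(C)C)c(OC)c(OC(C)C)c1
A3 | alternative 1 | 3-methoxy-2-methyl-5-(propan-2-yloxy)phenol | COc1cc(OC(C)C)cc(O)c1C
A4 | alternative 2 | 2-[3,5-bis(benzyloxy)-4-methoxyphenyl]-5,7-dihydroxy-3-methoxy-8-methyl-4H-chromen-4-one | Cc1c(O)cc(O)c2c(=O)c(OC)c(-c3cc(OCc4ccccc4)c(OC)c(OCc4ccccc4)c3)oc12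
A5 | alternative 2 | methyl 3-{6-[3,5-bis(benzyloxy)-4-methoxyphenyl]-2-ethyl-5-methoxy-4-oxo-4H-pyran-3-yl}-3-oxopropanoate | CCc1oc(-c2cc(OCc3ccccc3)c(OC)c(OCc3ccccc3)c2)c(OC)c(=O)c1C(=O)CC(=O)OC
A6 | alternative 3 | 5-(benzyloxy)-2-[3,5-bis(benzyloxy)-4-methoxyphenyl]-3,7-dimethoxy-8-methyl-4H-chromen-4-one | COc1cc(OCc2ccccc2)c2c(=O)c(OC)c(-c3cc(OCc4ccccc4)c(OC)c(OCc4ccccc4)c3)oc2c1C
A7 | alternative 3 | 1-[6-(benzyloxy)-2-fluoro-4-methoxy-3-methylphenyl]-3-[3,5-bis(benzyloxy)-4-methoxyphenyl]-2-methoxypropane-1,3-dione (racemic) | COC(C(=O)c1c(F)c(C)c(OC)cc1OCc1ccccc1)C(=O)c1cc(OCc2ccccc2)c(OC)c(OCc2ccccc2)c1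
A8 | alternative 3 | 5-(benzyloxy)-1-fluoro-3-methoxy-2-methylbenzene | COc1cc(OCc2ccccc2)cc(F)c1C
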